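Assumption: the target has no stereocentre or stereogenic axis, so there is no enantiomer to control; the sp3 centres of 3–5 form as mixtures and disappear on aromatisation.

## Retrosynthetic overview

1. Target 21 comes from C-3 formylation of depside 19, whose only aromatic C–H is on ring A; 19 comes from the aryl ester bond between acid 16 (ring A) and phenol 14 (ring B).
2. Both 14 and 16 derive from one arene, methyl 2,4-dihydroxy-5,6-dimethylbenzoate 7. Ring B gains its third methyl by formylation/reduction (7 → 9 → 11), then 4-O-benzylation, 2-O-methylation and debenzylation. Ring A needs only bis-benzylation and saponification.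
3. Arene 7 comes from cyclohexane-1,3-dione 4 by bromination–dehydrobromination and hydrodebromination.
4. Dione 4 comes from the key C–C bond: intermolecular Michael addition of dimethyl malonate 1 to enone 2, followed by Claisen ring closure.
5. Ring order: the single carbocycle is built once (1 + 2), aromatised, then split into the ring A and ring B series; no other ring is formed.

## Route

Step 1
Reactants: 1 dimethyl malonate; 2 (E)-3-methylpent-3-en-2-one
Product: 4 methyl 5,6-dimethyl-2,4-dioxocyclohexane-1-carboxylate, via Michael adduct 3 (not isolated)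
Conditions: NaOMe (1.1 equiv), MeOH, reflux, 8 h; then aq. HCl, 0 °C
Reagents that add atoms: none
Why: Michael addition of the malonate anion to the β-carbon of 2 forms the key fragment-joining C–C bond, and the methyl-ketone enolate of 3 then closes the six-membered ring by intramolecular Claisen (Dieckmann-type) condensation, driven by the stable 1,3-dione enolate, the three sp3 centres forming unselectively because they are erased in step 2.

Step 2
Reactants: 4 methyl 5,6-dimethyl-2,4-dioxocyclohexane-1-carboxylate
Product: 6 methyl 3-bromo-2,4-dihydroxy-5,6-dimethylbenzoate, via bromo-dione 5 (not isolated)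
Conditions: Br2 (2.1 equiv), AcOH, 15 °C to rt, 16 h
Reagents that add atoms: bromine, BrBr
Why: Bromination of the enolised 1,3-dione and loss of HBr (bromination–dehydrobromination) aromatises the ring, and the second equivalent of Br2 deliberately fills the only free position (C-3) by electrophilic aromatic substitution so that one product is obtained instead of an arene/bromoarene mixture.

Step 3
Reactants: 6 methyl 3-bromo-2,4-dihydroxy-5,6-dimethylbenzoate
Product: 7 methyl 2,4-dihydroxy-5,6-dimethylbenzoate
Conditions: H2 (1 atm), 10% Pd/C, NaOAc (1.5 equiv), MeOH, rt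
Reagents that add atoms: none
Why: Catalytic hydrodehalogenation of the aryl bromide over Pd/C with NaOAc as HBr scavenger leaves the ester and phenols untouched.

Step 4
Reactants: 7 methyl 2,4-dihydroxy-5,6-dimethylbenzoate
Product: 9 methyl 3-formyl-2,4-dihydroxy-5,6-dimethylbenzoate, via chloro ether 8 (not isolated)
Conditions: Cl2CHOMe (1.5 equiv), TiCl4 (3 equiv), CH2Cl2, 0 °C to rt; then ice-cold 1 M HCl
Reagents that add atoms: dichloromethyl methyl ether, COC(Cl)Cl; water, O
Why: Rieche formylation (electrophilic aromatic substitution by the TiCl4-activated dichloromethyl ether) can only occur at C-3, the single free position flanked by both hydroxyls, and aqueous work-up hydrolyses the α-chloro ether to the aldehyde.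

Step 5
Reactants: 9 methyl 3-formyl-2,4-dihydroxy-5,6-dimethylbenzoate
Product: 11 methyl 2,4-dihydroxy-3,5,6-trimethylbenzoate, via benzylic alcohol 10 (not isolated)
Conditions: Et3SiH (3 equiv), CF3CO2H, CH2Cl2, 0 °C to rt
Reagents that add atoms: none
Why: Ionic hydrogenation reduces the aldehyde to the benzylic alcohol, which ionises to a cation stabilised by both ortho hydroxyls and takes a second hydride to give the methyl group, the fully substituted ring excluding diarylmethane formation.

Step 6
Reactants: 11 methyl 2,4-dihydroxy-3,5,6-trimethylbenzoate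
Product: 12 methyl 4-(benzyloxy)-2-hydroxy-3,5,6-trimethylbenzoate
Conditions: BnBr (1.05 equiv), K2CO3 (1.1 equiv), acetone, reflux
Reagents that add atoms: benzyl bromide, BrCc1ccccc1
Why: Williamson etherification selects the 4-OH because the 2-OH is locked in a strong hydrogen bond to the ester carbonyl and is much less acidic and nucleophilic under mild carbonate conditions.

Step 7
Reactants: 12 methyl 4-(benzyloxy)-2-hydroxy-3,5,6-trimethylbenzoate
Product: 13 methyl 4-(benzyloxy)-2-methoxy-3,5,6-trimethylbenzoate
Conditions: MeI (3 equiv), K2CO3 (3 equiv), DMF, 50 °C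
Reagents that add atoms: iodomethane, CI
Why: Williamson O-methylation of the remaining chelated phenol succeeds under more forcing conditions (excess MeI, polar aprotic solvent, heat) with no other nucleophilic site left.

Step 8
Reactants: 13 methyl 4-(benzyloxy)-2-methoxy-3,5,6-trimethylbenzoate
Product: 14 methyl 4-hydroxy-2-methoxy-3,5,6-trimethylbenzoate
Conditions: H2 (1 atm), 10% Pd/C, EtOAc/MeOH, rt
Reagents that add atoms: none
Why: Hydrogenolysis of the benzyl ether frees only the 4-OH, the methyl ether and methyl ester being inert.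

Step 9
Reactants: 7 methyl 2,4-dihydroxy-5,6-dimethylbenzoate
Product: 15 methyl 2,4-bis(benzyloxy)-5,6-dimethylbenzoate
Conditions: BnBr (2.5 equiv), K2CO3 (3 equiv), DMF, 60 °C
Reagents that add atoms: benzyl bromide, BrCc1ccccc1
Why: Exhaustive Williamson benzylation protects both phenols of ring A, including the chelated 2-OH, so that the acid can later be activated without self-acylation.

Step 10
Reactants: 15 methyl 2,4-bis(benzyloxy)-5,6-dimethylbenzoate
Product: 16 2,4-bis(benzyloxy)-5,6-dimethylbenzoic acid
Conditions: KOH (10 equiv), DMSO/H2O 4:1, 90 °C; then 2 M HCl, 0 °C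
Reagents that add atoms: potassium hydroxide, [K+].[OH-]
Why: Saponification of the di-ortho-substituted benzoate is achieved with the poorly solvated, highly nucleophilic hydroxide of KOH in aqueous DMSO, the benzyl ethers being stable and the O-protected acid not prone to decarboxylation.

Step 11
Reactants: 16 2,4-bis(benzyloxy)-5,6-dimethylbenzoic acid; 14 methyl 4-hydroxy-2-methoxy-3,5,6-trimethylbenzoate
Product: 18 methyl 4-{[2,4-bis(benzyloxy)-5,6-dimethylbenzoyl]oxy}-2-methoxy-3,5,6-trimethylbenzoate, via mixed anhydride 17 (not isolated)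
Conditions: (CF3CO)2O (4 equiv), toluene, 0 °C to rt, 12 h; aq. NaHCO3 work-up
Reagents that add atoms: none
Why: Esterification via the mixed trifluoroacetic anhydride works because the anhydride ionises to a linear acylium ion stabilised by the ortho and para benzyloxy groups, which acylates even the di-ortho-methylated phenol.

Step 12
Reactants: 18 methyl 4-{[2,4-bis(benzyloxy)-5,6-dimethylbenzoyl]oxy}-2-methoxy-3,5,6-trimethylbenzoate
Product: 19 methyl 4-[(2,4-dihydroxy-5,6-dimethylbenzoyl)oxy]-2-methoxy-3,5,6-trimethylbenzoate
Conditions: H2 (1 atm), 10% Pd/C, EtOAc, rt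
Reagents that add atoms: none
Why: Hydrogenolysis removes both benzyl ethers while the aryl ester, methyl ester and methyl ether survive, and no aldehyde is yet present to be over-reduced.

Step 13
Reactants: 19 methyl 4-[(2,4-dihydroxy-5,6-dimethylbenzoyl)oxy]-2-methoxy-3,5,6-trimethylbenzoate
Product: 21 methyl 4-[(3-formyl-2,4-dihydroxy-5,6-dimethylbenzoyl)oxy]-2-methoxy-3,5,6-trimethylbenzoate, via chloro ether 20 (not isolated)
Conditions: Cl2CHOMe (2 equiv), TiCl4 (4 equiv), CH2Cl2, −20 to 0 °C; then ice-cold 1 M HCl
Reagents that add atoms: dichloromethyl methyl ether, COC(Cl)Cl; water, O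
Why: Rieche formylation is regiochemically unambiguous because the depside has a single aromatic C–H (C-3 of ring A between the two hydroxyls, ring B being hexasubstituted), low temperature preserves the aryl ester, and the achiral product requires no stereocontrol.

## Compound list

1 | dimethyl malonate | COC(=O)CC(=O)OC | starting material
2 | (E)-3-methylpent-3-en-2-one | C/C=C(\C)C(C)=O | starting material
3 | dimethyl 2-(3-methyl-4-oxopentan-2-yl)propanedioate (Michael adduct, diastereomer mixture, not isolated) | COC(=O)C(C(=O)OC)C(C)C(C)C(C)=O | intermediate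
4 | methyl 5,6-dimethyl-2,4-dioxocyclohexane-1-carboxylate (diastereomer and tautomer mixture) | COC(=O)C1C(C)C(C)C(=O)CC1=O | intermediate
5 | methyl 3-bromo-5,6-dimethyl-2,4-dioxocyclohexane-1-carboxylate (not isolated) | COC(=O)C1C(C)C(C)C(=O)C(Br)C1=O | intermediate
6 | methyl 3-bromo-2,4-dihydroxy-5,6-dimethylbenzoate | COC(=O)c1c(C)c(C)c(O)c(Br)c1O | intermediate
7 | methyl 2,4-dihydroxy-5,6-dimethylbenzoate | COC(=O)c1c(C)c(C)c(O)cc1O | intermediate
8 | methyl 3-[chloro(methoxy)methyl]-2,4-dihydroxy-5,6-dimethylbenzoate (not isolated) | COC(=O)c1c(C)c(C)c(O)c(C(Cl)OC)c1O | intermediate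
9 | methyl 3-formyl-2,4-dihydroxy-5,6-dimethylbenzoate | COC(=O)c1c(C)c(C)c(O)c(C=O)c1O | intermediate
10 | methyl 2,4-dihydroxy-3-(hydroxymethyl)-5,6-dimethylbenzoate (not isolated) | COC(=O)c1c(C)c(C)c(O)c(CO)c1O | intermediate
11 | methyl 2,4-dihydroxy-3,5,6-trimethylbenzoate | COC(=O)c1c(C)c(C)c(O)c(C)c1O | intermediate
12 | methyl 4-(benzyloxy)-2-hydroxy-3,5,6-trimethylbenzoate | COC(=O)c1c(C)c(C)c(OCc2ccccc2)c(C)c1O | intermediate
13 | methyl 4-(benzyloxy)-2-methoxy-3,5,6-trimethylbenzoate | COC(=O)c1c(C)c(C)c(OCc2ccccc2)c(C)c1OC | intermediate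
14 | methyl 4-hydroxy-2-methoxy-3,5,6-trimethylbenzoate | COC(=O)c1c(C)c(C)c(O)c(C)c1OC | intermediate
15 | methyl 2,4-bis(benzyloxy)-5,6-dimethylbenzoate | COC(=O)c1c(C)c(C)c(OCc2ccccc2)cc1OCc1ccccc1 | intermediate
16 | 2,4-bis(benzyloxy)-5,6-dimethylbenzoic acid | OC(=O)c1c(C)c(C)c(OCc2ccccc2)cc1OCc1ccccc1 | intermediate
17 | 2,4-bis(benzyloxy)-5,6-dimethylbenzoic trifluoroacetic anhydride (not isolated) | FC(F)(F)C(=O)OC(=O)c1c(C)c(C)c(OCc2ccccc2)cc1OCc1ccccc1 | intermediate
18 | methyl 4-{[2,4-bis(benzyloxy)-5,6-dimethylbenzoyl]oxy}-2-methoxy-3,5,6-trimethylbenzoate | COC(=O)c1c(C)c(C)c(OC(=O)c2c(C)c(C)c(OCc3ccccc3)cc2OCc2ccccc2)c(C)c1OC | intermediate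
19 | methyl 4-[(2,4-dihydroxy-5,6-dimethylbenzoyl)oxy]-2-methoxy-3,5,6-trimethylbenzoate | COC(=O)c1c(C)c(C)c(OC(=O)c2c(C)c(C)c(O)cc2O)c(C)c1OC | intermediate
20 | methyl 4-({3-[chloro(methoxy)methyl]-2,4-dihydroxy-5,6-dimethylbenzoyl}oxy)-2-methoxy-3,5,6-trimethylbenzoate (not isolated) | COC(=O)c1c(C)c(C)c(OC(=O)c2c(C)c(C)c(O)c(C(Cl)OC)c2O)c(C)c1OC | intermediate
21 | methyl 4-[(3-formyl-2,4-dihydroxy-5,6-dimethylbenzoyl)oxy]-2-methoxy-3,5,6-trimethylbenzoate | COC(=O)c1c(C)c(C)c(OC(=O)c2c(C)c(C)c(O)c(C=O)c2O)c(C)c1OC | target

## Step count and risks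

Total step count: 13. Longest linear sequence: 11 steps (steps 1–8, then 11–13); the ring A branch (steps 9–10) leaves the trunk at 7.

Three steps most likely to fail:

Step 13 (late formylation of the depside). TiCl4 could cleave or chelate the depside, or conversion could stall on the ester-deactivated, hydrogen-bonded ring. The fallback installs the formyl group before the coupling. It sets out from aldehyde ester 9, already made in step 4. The hindered methyl ester is cleaved through its acylium ion in cold concentrated H2SO4 and quenched on ice to give 3-formyl-2,4-dihydroxy-5,6-dimethylbenzoic acid F1. The ring is fully substituted, so sulfonation is not possible. F1 is then esterified directly with phenol 14 using (CF3CO)2O in toluene, its two chelated hydroxyls being poor nucleophiles, and the route is rejoined at target 21.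

Step 11 (coupling of a di-ortho-substituted acid with a di-ortho-methyl phenol). If the mixed-anhydride method gives low conversion or attacks the ortho benzyl ether, the fallback uses a preformed electrophile and a preformed nucleophile. It sets out from acid 16, which is converted with oxalyl chloride and catalytic DMF in CH2Cl2 into 2,4-bis(benzyloxy)-5,6-dimethylbenzoyl chloride F2. Phenol 14 is deprotonated with NaH in THF to sodium 3-methoxy-4-(methoxycarbonyl)-2,5,6-trimethylphenolate F3. F2 and F3 are combined in THF from 0 °C to reflux, and the route is rejoined at depside 18.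

Step 6 (regioselective mono-benzylation). If the hindered 4-OH (two ortho methyls) reacts too slowly and mixtures of mono- and bis-ethers result, selective protection is replaced by selective deprotection. Setting out from 11, both phenols are benzylated (BnBr 3 equiv, K2CO3, DMF, 70 °C) to methyl 2,4-bis(benzyloxy)-3,5,6-trimethylbenzoate F4. BCl3 (1.1 equiv, CH2Cl2, −78 °C) then chelates between the ester carbonyl and the ortho ether oxygen and removes only the 2-O-benzyl group, rejoining the route at 12.

## Further compounds

F1 | step 13 | 3-formyl-2,4-dihydroxy-5,6-dimethylbenzoic acid | O=Cc1c(O)c(C)c(C)c(C(=O)O)c1O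
F2 | step 11 | 2,4-bis(benzyloxy)-5,6-dimethylbenzoyl chloride | ClC(=O)c1c(C)c(C)c(OCc2ccccc2)cc1OCc1ccccc1
F3 | step 11 | sodium 3-methoxy-4-(methoxycarbonyl)-2,5,6-trimethylphenolate | COC(=O)c1c(C)c(C)c([O-])c(C)c1OC.[Na+]
F4 | step 6 | methyl 2,4-bis(benzyloxy)-3,5,6-trimethylbenzoate | COC(=O)c1c(C)c(C)c(OCc2ccccc2)c(C)c1OCc1ccccc1
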